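**Retrosynthetic overview**
1. Ester C–O bond last: IN0146 ⇒ hydroxy ketone 20 + linoleic acid 34; the acid ⇐ Lindlar reduction of the 9,12-diyne ⇐ dec-9-ynoic acid + oct-2-ynyl tosylate.
2. Side chain: C(=CH2)CH2–CH2CH2OH ⇐ allyl anion of an isopropenyl group + oxirane; isopropenyl–ring bond ⇐ Zweifel olefination of a trans-cyclobutyl pinacol boronate.
3. Both stereocentres ⇐ one enantioselective syn hydroboration of an achiral 1-alkyl-4,4-dimethylcyclobutene.
4. Cyclobutene ⇐ B-alkyl Suzuki coupling of 4,4-dimethylcyclobutenyl triflate with the 9-BBN adduct of 2-ethenyl-2-methyl-1,3-dioxolane.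
5. Ring order: the only ring, the cyclobutane, is made first, by semipinacol ring expansion of 1-isopropenylcyclopropanol to 2,2-dimethylcyclobutanone.

Assumption: the target is the trans enantiomer encoded by the SMILES, (1S,2R) when the ring is numbered from the alkenyl-bearing carbon and (1R,4S) when numbered from the carbon bearing the oxobutyl (or ketal) chain.
Assumption: the ligand in step 4 is a single enantiomer of DTBM-SEGPHOS; the facial sense of induction is not assigned in advance.
Assumption: formaldehyde is used as dry paraformaldehyde, and 1-ethoxycyclopropan-1-ol (cyclopropanone ethyl hemiacetal) is a catalogue chemical.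

**Step 1**
Reactants: 1 1-ethoxycyclopropan-1-ol; 2 prop-1-en-2-ylmagnesium bromide
Product: 5 2,2-dimethylcyclobutan-1-one, via cyclopropanone 3 (not isolated), via 1-(prop-1-en-2-yl)cyclopropan-1-ol 4 (not isolated)
Conditions: MeMgBr (1.0 equiv), THF, 0 °C; 2 (1.5 equiv), 65 °C; aq NH4Cl; crude in CH2Cl2, TsOH·H2O (10 mol%), 25 °C
Reagents that add atoms: none
Why: Grignard addition to the cyclopropanone released from the hemiacetal gives the 1-alkenylcyclopropanol, and protonation of its alkene terminus gives a tertiary cyclopropylcarbinyl cation that undergoes a semipinacol 1,2-alkyl shift (ring expansion of the three-membered to the four-membered ring, driven by C=O formation); no stereocentre is formed.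

**Step 2**
Reactants: 5 2,2-dimethylcyclobutan-1-one
Product: 7 4,4-dimethylcyclobut-1-en-1-yl trifluoromethanesulfonate, via potassium 4,4-dimethylcyclobut-1-en-1-olate 6 (not isolated)
Conditions: KN(SiMe3)2, THF, −78 °C; PhNTf2, −78 → 0 °C
Reagents that add atoms: N-phenylbis(trifluoromethanesulfonimide) (O=S(=O)(N(c1ccccc1)S(=O)(=O)C(F)(F)F)C(F)(F)F)
Why: Enolisation is possible only towards the CH2 side, so O-triflation of the potassium enolate (enol triflate formation) gives a single regioisomer.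

**Step 3**
Reactants: 8 2-ethenyl-2-methyl-1,3-dioxolane; 7 4,4-dimethylcyclobut-1-en-1-yl trifluoromethanesulfonate
Product: 10 2-[2-(4,4-dimethylcyclobut-1-en-1-yl)ethyl]-2-methyl-1,3-dioxolane, via 9-[2-(2-methyl-1,3-dioxolan-2-yl)ethyl]-9-borabicyclo[3.3.1]nonane 9 (not isolated)
Conditions: 8, 9-BBN-H, THF, 0 → 25 °C; then 7, Pd(dppf)Cl2 (5 mol%), K3PO4 (3 M aq), THF/DMF, 50 °C
Reagents that add atoms: none
Why: Anti-Markovnikov hydroboration of the vinyl ketal followed by B-alkyl Suzuki–Miyaura coupling (oxidative addition of the alkenyl triflate to zerovalent palladium, base-assisted transmetalation, reductive elimination) forms the C(sp2)–C(sp3) bond; no stereocentre is formed.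

**Step 4**
Reactants: 10 2-[2-(4,4-dimethylcyclobut-1-en-1-yl)ethyl]-2-methyl-1,3-dioxolane
Product: 11 2-{2-[(1R,4S)-2,2-dimethyl-4-(4,4,5,5-tetramethyl-1,3,2-dioxaborolan-2-yl)cyclobutyl]ethyl}-2-methyl-1,3-dioxolane
Conditions: Cu(OAc)2 (5 mol%), DTBM-SEGPHOS (5.5 mol%; the enantiomer that gives the (1R,4S) product), HBpin (1.5 equiv), THF, 40 °C
Reagents that add atoms: pinacolborane ([H]B1OC(C)(C)C(C)(C)O1)
Why: Proposed new method: CuH-catalysed enantioselective hydroboration of an unactivated 1-alkyl-4,4-dimethylcyclobutene, in which the monovalent copper hydride (formed from divalent copper acetate and HBpin) adds syn across the strained trisubstituted alkene with copper on the less hindered CH carbon and hydride on the alkyl-bearing carbon, the bisphosphine selects one of the two enantiotopic faces, and stereoretentive σ-bond metathesis of the cyclobutylcopper with HBpin gives the trans boronate, so both stereocentres (1R,4S) are set here; the closest known reactions are CuH/bisphosphine hydroboration of styrenes and strained bicyclic alkenes and CuH hydroamination of 1-arylcyclobutenes.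

**Step 5**
Reactants: 11 2-{2-[(1R,4S)-2,2-dimethyl-4-(4,4,5,5-tetramethyl-1,3,2-dioxaborolan-2-yl)cyclobutyl]ethyl}-2-methyl-1,3-dioxolane; 12 2-bromoprop-1-ene
Product: 16 2-{2-[(1R,4S)-2,2-dimethyl-4-(prop-1-en-2-yl)cyclobutyl]ethyl}-2-methyl-1,3-dioxolane, via prop-1-en-2-yllithium 13 (not isolated), via lithium alkenylboronate complex 14 (not isolated), via β-iodoalkylboronate 15 (not isolated)
Conditions: 12, t-BuLi (2 equiv per 12), THF, −78 °C; 11, −78 °C; I2, MeOH/THF, −78 °C; NaOMe, MeOH, −78 → 25 °C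
Reagents that add atoms: none
Why: Zweifel olefination, in which iodination of the alkenyl boronate complex triggers a stereoretentive 1,2-metallate shift of the cyclobutyl carbon from boron to carbon and methoxide-induced anti elimination then gives the 1,1-disubstituted alkene with both ring stereocentres unchanged.

**Step 6**
Reactants: 16 2-{2-[(1R,4S)-2,2-dimethyl-4-(prop-1-en-2-yl)cyclobutyl]ethyl}-2-methyl-1,3-dioxolane; 17 oxirane
Product: 20 4-[(1R,4S)-4-(5-hydroxypent-1-en-2-yl)-2,2-dimethylcyclobutyl]butan-2-one, via allylpotassium 18 (not isolated), via hydroxy ketal 19 (not isolated)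
Conditions: n-BuLi, KOt-Bu (Schlosser base), THF/hexane, −78 → −50 °C; 17, −78 → 0 °C; then 1 M HCl, THF, 25 °C
Reagents that add atoms: water (O)
Why: Superbase allylic metalation removes a proton from the isopropenyl methyl group kinetically, the symmetrical allyl anion opens oxirane at either CH2 terminus to the same homologated alcohol, and the acidic work-up hydrolyses the dioxolane (acetal hydrolysis); the stereocentres are not touched.

**Step 7**
Reactants: 21 hept-1-yne; 22 formaldehyde
Product: 25 oct-2-yn-1-yl 4-methylbenzenesulfonate, via lithium hept-1-yn-1-ide 23 (not isolated), via lithium oct-2-yn-1-olate 24 (not isolated)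
Conditions: n-BuLi, THF, −78 °C; (CH2O)n, −78 → 25 °C; TsCl, −20 → 0 °C
Reagents that add atoms: 4-methylbenzenesulfonyl chloride (Cc1ccc(cc1)S(Cl)(=O)=O)
Why: Acetylide hydroxymethylation followed by O-sulfonylation of the lithium alkoxide in the same flask gives the primary propargylic tosylate.

**Step 8**
Reactants: 26 5-chloropent-1-yne; 27 5-bromopentanoic acid
Product: 31 dec-9-ynoic acid, via (5-chloropent-1-yn-1-yl)magnesium bromide 28 (not isolated), via [5-(chloromagnesio)pent-1-yn-1-yl]magnesium bromide 29 (not isolated), via bromomagnesium 5-bromopentanoate 30 (not isolated)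
Conditions: 26, EtMgBr (1 equiv), THF, 40 °C; Mg, 65 °C; added to 27/EtMgBr (1 equiv), Li2CuCl4 (3 mol%), THF, −20 → 25 °C; 2 M HCl
Reagents that add atoms: none
Why: Kochi-type copper-catalysed sp3–sp3 Grignard cross-coupling, in which the alkyne C–H is masked as its magnesium acetylide and the acid as its magnesium carboxylate so that only the primary alkyl Grignard end displaces the primary bromide.

**Step 9**
Reactants: 31 dec-9-ynoic acid; 25 oct-2-yn-1-yl 4-methylbenzenesulfonate
Product: 33 octadeca-9,12-diynoic acid, via bromomagnesium 10-(bromomagnesio)dec-9-ynoate 32 (not isolated)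
Conditions: EtMgBr (2.1 equiv), THF, 45 °C; CuBr·SMe2 (10 mol%), 25, 25 → 50 °C; 2 M HCl
Reagents that add atoms: none
Why: Copper-catalysed propargylic substitution of the tosylate by the alkynyl Grignard end of the dianion (classical skipped-diyne synthesis) gives the 1,4-diyne.

**Step 10**
Reactants: 33 octadeca-9,12-diynoic acid
Product: 34 (9Z,12Z)-octadeca-9,12-dienoic acid
Conditions: H2 (1 atm), Pd/CaCO3 poisoned with Pb(OAc)2 (Lindlar catalyst), quinoline, EtOAc, 20 °C
Reagents that add atoms: none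
Why: Lindlar semi-hydrogenation adds H2 syn to each alkyne and stops at the alkene, giving both Z double bonds of the skipped diene.

**Step 11**
Reactants: 20 4-[(1R,4S)-4-(5-hydroxypent-1-en-2-yl)-2,2-dimethylcyclobutyl]butan-2-one; 34 (9Z,12Z)-octadeca-9,12-dienoic acid
Product: 35 4-[(1S,2R)-3,3-dimethyl-2-(3-oxobutyl)cyclobutyl]pent-4-en-1-yl (9Z,12Z)-octadeca-9,12-dienoate (IN0146)
Conditions: EDC·HCl, DMAP, CH2Cl2, 0 → 25 °C
Reagents that add atoms: none
Why: Steglich esterification (carbodiimide activation, DMAP acyl transfer) acylates the primary alcohol under neutral conditions that leave the ketone, the 1,1-disubstituted alkene and the skipped Z,Z-diene untouched.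

**Compound list**
1 | 1-ethoxycyclopropan-1-ol | CCOC1(O)CC1 | starting material
2 | prop-1-en-2-ylmagnesium bromide | CC(=C)[Mg]Br | starting material
3 | cyclopropanone | O=C1CC1 | intermediate
4 | 1-(prop-1-en-2-yl)cyclopropan-1-ol | CC(=C)C1(O)CC1 | intermediate
5 | 2,2-dimethylcyclobutan-1-one | CC1(C)CCC1=O | intermediate
6 | potassium 4,4-dimethylcyclobut-1-en-1-olate | [K+].[O-]C1=CCC1(C)C | intermediate
7 | 4,4-dimethylcyclobut-1-en-1-yl trifluoromethanesulfonate | CC1(C)CC=C1OS(=O)(=O)C(F)(F)F | intermediate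
8 | 2-ethenyl-2-methyl-1,3-dioxolane | C=CC1(C)OCCO1 | starting material
9 | 9-[2-(2-methyl-1,3-dioxolan-2-yl)ethyl]-9-borabicyclo[3.3.1]nonane | CC1(CCB2C3CCCC2CCC3)OCCO1 | intermediate
10 | 2-[2-(4,4-dimethylcyclobut-1-en-1-yl)ethyl]-2-methyl-1,3-dioxolane | CC1(CCC2=CCC2(C)C)OCCO1 | intermediate
11 | 2-{2-[(1R,4S)-2,2-dimethyl-4-(4,4,5,5-tetramethyl-1,3,2-dioxaborolan-2-yl)cyclobutyl]ethyl}-2-methyl-1,3-dioxolane | CC1(C)OB(OC1(C)C)[C@H]2CC(C)(C)[C@@H]2CCC3(C)OCCO3 | intermediate
12 | 2-bromoprop-1-ene | CC(Br)=C | starting material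
13 | prop-1-en-2-yllithium | [Li]C(C)=C | intermediate
14 | lithium {(1S,2R)-3,3-dimethyl-2-[2-(2-methyl-1,3-dioxolan-2-yl)ethyl]cyclobutyl}(prop-1-en-2-yl)(pinacolato)borate | [Li+].C=C(C)[B-]1(OC(C)(C)C(C)(C)O1)[C@H]2CC(C)(C)[C@@H]2CCC3(C)OCCO3 | intermediate
15 | 2-{2-[(1R,4S)-4-[1-iodo-2-(4,4,5,5-tetramethyl-1,3,2-dioxaborolan-2-yl)propan-2-yl]-2,2-dimethylcyclobutyl]ethyl}-2-methyl-1,3-dioxolane (new boron-bearing carbon unassigned) | ICC(C)(B1OC(C)(C)C(C)(C)O1)[C@H]2CC(C)(C)[C@@H]2CCC3(C)OCCO3 | intermediate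
16 | 2-{2-[(1R,4S)-2,2-dimethyl-4-(prop-1-en-2-yl)cyclobutyl]ethyl}-2-methyl-1,3-dioxolane | C=C(C)[C@H]1CC(C)(C)[C@@H]1CCC2(C)OCCO2 | intermediate
17 | oxirane | C1CO1 | starting material
18 | {2-[(1S,2R)-3,3-dimethyl-2-[2-(2-methyl-1,3-dioxolan-2-yl)ethyl]cyclobutyl]prop-2-en-1-yl}potassium | [K]CC(=C)[C@H]1CC(C)(C)[C@@H]1CCC2(C)OCCO2 | intermediate
19 | 4-[(1S,2R)-3,3-dimethyl-2-[2-(2-methyl-1,3-dioxolan-2-yl)ethyl]cyclobutyl]pent-4-en-1-ol | C=C(CCCO)[C@H]1CC(C)(C)[C@@H]1CCC2(C)OCCO2 | intermediate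
20 | 4-[(1R,4S)-4-(5-hydroxypent-1-en-2-yl)-2,2-dimethylcyclobutyl]butan-2-one | C=C(CCCO)[C@H]1CC(C)(C)[C@@H]1CCC(C)=O | intermediate
21 | hept-1-yne | CCCCCC#C | starting material
22 | formaldehyde (used as paraformaldehyde) | C=O | starting material
23 | lithium hept-1-yn-1-ide | [Li]C#CCCCCC | intermediate
24 | lithium oct-2-yn-1-olate | [Li+].[O-]CC#CCCCCC | intermediate
25 | oct-2-yn-1-yl 4-methylbenzenesulfonate | CCCCCC#CCOS(=O)(=O)c1ccc(C)cc1 | intermediate
26 | 5-chloropent-1-yne | C#CCCCCl | starting material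
27 | 5-bromopentanoic acid | OC(=O)CCCCBr | starting material
28 | (5-chloropent-1-yn-1-yl)magnesium bromide | ClCCCC#C[Mg]Br | intermediate
29 | [5-(chloromagnesio)pent-1-yn-1-yl]magnesium bromide | Cl[Mg]CCCC#C[Mg]Br | intermediate
30 | bromomagnesium 5-bromopentanoate | BrCCCCC(=O)O[Mg]Br | intermediate
31 | dec-9-ynoic acid | C#CCCCCCCCC(=O)O | intermediate
32 | bromomagnesium 10-(bromomagnesio)dec-9-ynoate | Br[Mg]C#CCCCCCCCC(=O)O[Mg]Br | intermediate
33 | octadeca-9,12-diynoic acid | CCCCCC#CCC#CCCCCCCCC(=O)O | intermediate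
34 | (9Z,12Z)-octadeca-9,12-dienoic acid (linoleic acid) | CCCCC/C=C\C/C=C\CCCCCCCC(=O)O | intermediate
35 | 4-[(1S,2R)-3,3-dimethyl-2-(3-oxobutyl)cyclobutyl]pent-4-en-1-yl (9Z,12Z)-octadeca-9,12-dienoate (IN0146) | C=C(CCCOC(=O)CCCCCCC/C=C\C/C=C\CCCCC)[C@H]1CC(C)(C)[C@@H]1CCC(C)=O | target

**Step count**
Total: 11 steps. Longest linear sequence: 7 steps (1, 2, 3, 4, 5, 6, 11); the acid branch is 4 steps (7 or 8, then 9, 10, 11).

**Steps most likely to fail, with fallbacks**

Step 4 (the proposed new hydroboration; rate and enantioselectivity on this hindered unactivated cyclobutene are unproven). The fallback sets out from 10 and comes back at 11, and replaces catalysis by reagent control (Brown asymmetric hydroboration). Cyclobutene 10 is treated at −25 °C in THF with monoisopinocampheylborane (IpcBH2, made from (+)-α-pinene and freed from its TMEDA adduct with BF3·OEt2). The facial sense is chosen by analogy with 1-methylcyclopentene, which gives the (1S,2S)-trans product with this reagent. The product is [(1R,2S,3R,5R)-2,6,6-trimethylbicyclo[3.1.1]heptan-3-yl]{(1S,2R)-3,3-dimethyl-2-[2-(2-methyl-1,3-dioxolan-2-yl)ethyl]cyclobutyl}borane F1, which can be crystallised to raise the ee. Excess acetaldehyde then expels α-pinene and gives diethyl {(1S,2R)-3,3-dimethyl-2-[2-(2-methyl-1,3-dioxolan-2-yl)ethyl]cyclobutyl}boronate F2. Pinacol converts F2 into 11.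

Step 6 (the superbase may attack the ring methine or the dioxolane, and the yield of the oxirane opening is uncertain). The fallback sets out from 11 and comes back at 20, and carries the complete side chain in the alkenyllithium instead of building it by metalation. Purchased pent-4-yn-1-ol is hydrobrominated in the Markovnikov sense (HBr, Et4NBr, CH2Cl2) to 4-bromopent-4-en-1-ol F3. Silylation (TBSCl, imidazole) gives [(4-bromopent-4-en-1-yl)oxy](tert-butyl)dimethylsilane F4, and t-BuLi at −78 °C gives {5-[(tert-butyldimethylsilyl)oxy]pent-1-en-2-yl}lithium F5. Addition of F5 to 11 gives the lithium alkenylboronate complex F6, I2 gives the β-iodoalkylboronate F7, and NaOMe gives tert-butyl({4-[(1S,2R)-3,3-dimethyl-2-[2-(2-methyl-1,3-dioxolan-2-yl)ethyl]cyclobutyl]pent-4-en-1-yl}oxy)dimethylsilane F8. 1 M HCl in THF removes the silyl group and the dioxolane together to give 20.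

Step 8 (formation of the unprotected di-Grignard reagent and its selective coupling with the bromo acid salt may be low-yielding). The fallback sets out from oxirane 17 together with purchased oct-1-yne and comes back at 31, and replaces the alkyl–alkyl coupling by an alkyne zipper. Oct-1-yne is deprotonated with n-BuLi to lithium oct-1-yn-1-ide F9, which opens 17 in the presence of BF3·OEt2 to give dec-3-yn-1-ol F10. KNH(CH2)3NH2 (from KH and propane-1,3-diamine) moves the triple bond to the chain end to give dec-9-yn-1-ol F11. Oxidation with CrO3/H2SO4 in acetone gives 31.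

**Further compounds**
F1 | step 4 | [(1R,2S,3R,5R)-2,6,6-trimethylbicyclo[3.1.1]heptan-3-yl]{(1S,2R)-3,3-dimethyl-2-[2-(2-methyl-1,3-dioxolan-2-yl)ethyl]cyclobutyl}borane | C[C@@H]1[C@H]2C[C@H](C2(C)C)C[C@H]1B[C@H]3CC(C)(C)[C@@H]3CCC4(C)OCCO4
F2 | step 4 | diethyl {(1S,2R)-3,3-dimethyl-2-[2-(2-methyl-1,3-dioxolan-2-yl)ethyl]cyclobutyl}boronate | CCOB(OCC)[C@H]1CC(C)(C)[C@@H]1CCC2(C)OCCO2
F3 | step 6 | 4-bromopent-4-en-1-ol | C=C(Br)CCCO
F4 | step 6 | [(4-bromopent-4-en-1-yl)oxy](tert-butyl)dimethylsilane | C=C(Br)CCCO[Si](C)(C)C(C)(C)C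
F5 | step 6 | {5-[(tert-butyldimethylsilyl)oxy]pent-1-en-2-yl}lithium | [Li]C(=C)CCCO[Si](C)(C)C(C)(C)C
F6 | step 6 | lithium {5-[(tert-butyldimethylsilyl)oxy]pent-1-en-2-yl}{(1S,2R)-3,3-dimethyl-2-[2-(2-methyl-1,3-dioxolan-2-yl)ethyl]cyclobutyl}(pinacolato)borate | [Li+].C=C(CCCO[Si](C)(C)C(C)(C)C)[B-]1(OC(C)(C)C(C)(C)O1)[C@H]2CC(C)(C)[C@@H]2CCC3(C)OCCO3
F7 | step 6 | tert-butyl({5-iodo-4-[(1S,2R)-3,3-dimethyl-2-[2-(2-methyl-1,3-dioxolan-2-yl)ethyl]cyclobutyl]-4-(4,4,5,5-tetramethyl-1,3,2-dioxaborolan-2-yl)pentyl}oxy)dimethylsilane | ICC(CCCO[Si](C)(C)C(C)(C)C)(B1OC(C)(C)C(C)(C)O1)[C@H]2CC(C)(C)[C@@H]2CCC3(C)OCCO3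
F8 | step 6 | tert-butyl({4-[(1S,2R)-3,3-dimethyl-2-[2-(2-methyl-1,3-dioxolan-2-yl)ethyl]cyclobutyl]pent-4-en-1-yl}oxy)dimethylsilane | C=C(CCCO[Si](C)(C)C(C)(C)C)[C@H]1CC(C)(C)[C@@H]1CCC2(C)OCCO2
F9 | step 8 | lithium oct-1-yn-1-ide | [Li]C#CCCCCCC
F10 | step 8 | dec-3-yn-1-ol | CCCCCCC#CCCO
F11 | step 8 | dec-9-yn-1-ol | C#CCCCCCCCCO
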